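**Strategy**

The route rests on closing ring B last through the C7–C8 bond (labdane numbering). An intramolecular Nozaki–Hiyama–Kishi reaction of a C8 alkenyl triflate with a C7 aldehyde creates, in one operation, the six-membered ring, the exocyclic C8=C17 methylene group and the axial C7 carbinol; it exploits the allylic alcohol unit C7(OH)–C8(=C17H2) of ring B. Its precursor is a fully substituted ring A cyclohexane (C2, C4, C5 and C10 in place) that carries the C6–C7 acetaldehyde arm on C5 and, on C10, the C9 stereocentre with the triflate and the Z-configured side chain; C9 is set by lithiation–borylation of a tertiary boronic ester.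

Key step: step 20

Remark on the chemistry: labdane numbering is used for every intermediate; β is the face of the C10 methyl group (C20) in the target, α the face of H-5.

**Route**

Step 1
Reactants: 1 methyl 4,4-dimethoxybutanoate
Product: 2 4,4-dimethoxybutanal
Conditions: iBu2AlH (DIBAL-H), CH2Cl2, −78 °C; aq. potassium sodium tartrate
Reagents that add atoms: none
Why: Partial ester reduction, the aluminium hemiacetal being stable at −78 °C and releasing the aldehyde on work-up; no stereocentre is formed.

Step 2
Reactants: 2 4,4-dimethoxybutanal; 3 methyl (E)-4-oxopent-2-enoate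
Product: 5 methyl trans-2-(2,2-dimethoxyethyl)-5-oxocyclohex-3-ene-1-carboxylate (ring A enone with β C6–C7 arm on C5 and α ester on C4), via Michael adduct 4 (not isolated)
Conditions: (R)-α,α-diphenylprolinol trimethylsilyl ether (10 mol %), PhCO2H (10 mol %), toluene, 0 °C → rt; then camphorsulfonic acid (10 mol %), 4 Å MS, 40 °C
Reagents that add atoms: none
Why: Enamine-catalysed Michael addition of the aldehyde to the carbon β to the ketone of the keto enoate, the (R)-diarylprolinol silyl ether directing attack to the Re face of the E-enamine and so setting C5, followed by intramolecular aldol condensation of the methyl ketone onto the aldehyde (Robinson-type annulation); the epimerisable C4 centre is re-set in step 8.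

Step 3
Reactants: 5 ring A enone
Product: 6 methyl 2-(2,2-dimethoxyethyl)-3-methyl-5-(trimethylsilyloxy)cyclohex-4-ene-1-carboxylate (C10 methyl α)
Conditions: MeMgBr, CuBr·SMe2 (10 mol %), Me3SiCl, THF, −78 °C
Reagents that add atoms: methylmagnesium bromide C[Mg]Br; chlorotrimethylsilane C[Si](C)(C)Cl
Why: Copper-catalysed 1,4-addition of the methyl Grignard reagent with in situ O-silylation of the enolate; the new C10 centre (methyl expected trans to the C5 arm) is planarised again in step 4.

Step 4
Reactants: 6 silyl enol ether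
Product: 7 methyl trans-2-(2,2-dimethoxyethyl)-3-methyl-5-oxocyclohex-3-ene-1-carboxylate (C1=C10 enone with C10 methyl)
Conditions: Pd(OAc)2, MeCN, rt
Reagents that add atoms: none
Why: Saegusa–Ito oxidation, in which the palladium enolate formed regiospecifically at C1 loses H-10 by β-hydride elimination and leaves C5 untouched.

Step 5
Reactants: 7 3-methyl enone
Product: 8 tertiary boronic ester ketone (C10: β-methyl and α-Bpin; C2 ketone)
Conditions: B2pin2, CuCl (5 mol %), NaOtBu (10 mol %), DPEphos (5 mol %), MeOH, THF, rt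
Reagents that add atoms: bis(pinacolato)diboron CC1(C)OB(OC1(C)C)B1OC(C)(C)C(C)(C)O1
Why: Copper-catalysed conjugate borylation of the β,β-disubstituted enone, the boryl copper species adding to C10 anti to the adjacent C5 arm so that boron is α and the methyl group β.

Step 6
Reactants: 8 boryl ketone
Product: 9 2α-alcohol (equatorial hydroxyl)
Conditions: SmI2, H2O, THF, 0 °C
Reagents that add atoms: none
Why: Electron-transfer (ketyl) reduction with SmI2–water should give the thermodynamically preferred equatorial 2α-alcohol, as dissolving-metal reductions do, whereas small hydrides would be steered to the wrong face by the axial C10 methyl group.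

Step 7
Reactants: 9 2α-alcohol
Product: 10 2α-tert-butyldimethylsilyl ether
Conditions: TBSCl, imidazole, DMF, rt
Reagents that add atoms: tert-butyldimethylsilyl chloride CC(C)(C)[Si](C)(C)Cl
Why: Standard silylation of the secondary alcohol; no stereocentre is affected.

Step 8
Reactants: 10 silyl ether ester
Product: 11 C4-methylated ester (4α-methyl, 4β-CO2Me)
Conditions: LiN(iPr)2, THF, −78 °C; MeI, DMPU, −78 → −20 °C
Reagents that add atoms: iodomethane CI
Why: Ester enolate alkylation in which methyl iodide approaches the exocyclic enolate from the α face, anti to the adjacent C5 arm and away from the axial C10 methyl group, leaving the ester axial (β) as in podocarpate-type alkylations.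

Step 9
Reactants: 12 pent-4-yn-1-ol
Product: 13 pent-4-yn-1-yl N,N-diisopropylcarbamate
Conditions: iPr2NC(O)Cl, Et3N, CH2Cl2, reflux
Reagents that add atoms: N,N-diisopropylcarbamoyl chloride CC(C)N(C(C)C)C(Cl)=O
Why: O-Carbamoylation of the primary alcohol installs the directing and leaving group for the later lithiation–borylation.

Step 10
Reactants: 13 alkynyl carbamate
Product: 14 methyl 6-(N,N-diisopropylcarbamoyloxy)hex-2-ynoate
Conditions: LiN(iPr)2, THF, −78 °C; ClCO2Me
Reagents that add atoms: methyl chloroformate COC(Cl)=O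
Why: Deprotonation of the terminal alkyne and C-acylation of the lithium acetylide give the ynoate.

Step 11
Reactants: 14 ynoate
Product: 15 methyl (Z)-6-(N,N-diisopropylcarbamoyloxy)-3-methylhex-2-enoate
Conditions: Me2CuLi (from MeLi and CuI), THF, −78 °C; MeOH, −78 °C
Reagents that add atoms: lithium dimethylcuprate [Li+].C[Cu-]C
Why: syn-Carbocupration of the ynoate and protonation of the alkenyl cuprate at −78 °C with retention place the chain cis to the ester, which is the Z geometry of the C13=C14 bond.

Step 12
Reactants: 15 (Z)-enoate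
Product: 16 (Z)-6-hydroxy-4-methylhex-4-en-1-yl N,N-diisopropylcarbamate
Conditions: iBu2AlH, CH2Cl2, −78 °C
Reagents that add atoms: none
Why: 1,2-Reduction of the conjugated ester to the allylic alcohol without touching the carbamate or the alkene geometry.

Step 13
Reactants: 16 allylic alcohol
Product: 17 (Z)-6-(tert-butyldimethylsilyloxy)-4-methylhex-4-en-1-yl N,N-diisopropylcarbamate
Conditions: TBSCl, imidazole, DMF, rt
Reagents that add atoms: tert-butyldimethylsilyl chloride CC(C)(C)[Si](C)(C)Cl
Why: Silylation protects the C15 hydroxyl against the organolithium steps.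

Step 14
Reactants: 17 side-chain carbamate; 11 tertiary boronic ester
Product: 20 secondary boronic ester with the C9–C10 bond (C9 bearing Bpin in the place of C8), via lithiated carbamate 18 (not isolated), via boronate complex 19 (not isolated)
Conditions: 17, sBuLi, (−)-sparteine, Et2O, −78 °C; then 11, −78 °C; MgBr2·OEt2, −78 °C → reflux
Reagents that add atoms: none
Why: Lithiation–borylation, in which sparteine-directed removal of the pro-S proton gives the (S)-α-lithio carbamate, boron is attacked with retention and the tertiary C10 group migrates anti to the departing carbamate (retention at C10, inversion at C9), so that C9 is set by the reagent; pinacol esters of tertiary boronic acids are known to take part in this homologation.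

Step 15
Reactants: 20 secondary boronic ester
Product: 23 methyl ketone (C8 carbonyl with C17 methyl on C9), via vinyl boronate complex 21 (not isolated), via enol ether 22 (not isolated)
Conditions: CH2=C(Li)OEt (from ethyl vinyl ether and tBuLi), THF, −78 °C; I2, MeOH, −78 °C; NaOMe; then 0.05 M aq. HCl, THF, 0 °C
Reagents that add atoms: ethyl vinyl ether C=COCC; water O
Why: Zweifel olefination with 1-ethoxyvinyllithium (iodine-triggered 1,2-migration with retention at C9, then anti-elimination) gives the 2-ethoxyalkene, whose hydrolysis is far faster than that of the dimethyl acetal and unveils the methyl ketone.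

Step 16
Reactants: 23 methyl ketone
Product: 24 alkenyl triflate (C8(OTf)=C17H2)
Conditions: KN(SiMe3)2, THF, −78 °C; PhNTf2
Reagents that add atoms: N-phenylbis(trifluoromethanesulfonimide) O=S(=O)(N(c1ccccc1)S(=O)(=O)C(F)(F)F)C(F)(F)F
Why: Kinetic deprotonation at the unhindered methyl group and O-triflation of the enolate give the 1,1-disubstituted alkenyl triflate without touching the hindered H-9 or the non-enolisable ester.

Step 17
Reactants: 24 triflate ester
Product: 25 primary alcohol (C19–OH)
Conditions: iBu2AlH (excess), CH2Cl2, −78 → 0 °C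
Reagents that add atoms: none
Why: Hydride reduction of the hindered axial ester to the neopentyl alcohol, a reaction that alkenyl triflates, silyl ethers and the acetal tolerate.

Step 18
Reactants: 25 primary alcohol
Product: 26 C19 acetate
Conditions: Ac2O, pyridine, DMAP, CH2Cl2, rt
Reagents that add atoms: acetic anhydride CC(=O)OC(C)=O
Why: DMAP-catalysed acetylation of the only free hydroxyl group installs the acetate of the target.

Step 19
Reactants: 26 acetate
Product: 27 aldehyde diol alkenyl triflate (C7 aldehyde, free 2α- and C15-hydroxyl groups)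
Conditions: 48% aq. HF, MeCN, 0 °C → rt
Reagents that add atoms: water O
Why: Aqueous HF cleaves both silyl ethers and hydrolyses the dimethyl acetal in one operation, while the acetate and the alkenyl triflate are stable to these conditions.

Step 20
Reactants: 27 aldehyde diol alkenyl triflate
Product: 28 19-acetoxylabda-8(17),13Z-diene-2α,7α,15-triol
Conditions: CrCl2 (excess), NiCl2 (2 mol %), DMF, rt, high dilution
Reagents that add atoms: none
Why: Zerovalent nickel, formed in situ from NiCl2 and CrCl2, inserts into the alkenyl C8–OTf bond and transmetalates to trivalent chromium, and the alkenylchromium species adds to the C7 aldehyde (intramolecular Nozaki–Hiyama–Kishi reaction). The closest known reaction type is the Ni/Cr-mediated cyclisation of alkenyl halide or triflate aldehydes to 2-methylenecycloalkanols. Ring B closes in a 6-exo-trig mode by formation of the C7–C8 bond. The new C7 stereocentre is controlled by the chair-like transition state that ring A enforces through its equatorial C6 and C9 arms (trans ring fusion): the chromium-bound carbonyl oxygen should take the pseudo-axial α position, because the pseudo-equatorial one would eclipse the C8=C17 bond (allylic 1,3-strain), which gives the 7α-alcohol. The step needs chemoselectivity for the aldehyde over the acetate, the free hydroxyl groups and the trisubstituted alkene, which the aldehyde selectivity and low basicity of organochromium reagents secure, and cyclisation over oligomerisation, which high dilution secures.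

Step 21
Reactants: 28 triol
Product: 29 target, 2α,7α-dihydroxy-15-oxolabda-8(17),13Z-dien-19-yl acetate
Conditions: TEMPO (10 mol %), PhI(OAc)2, CH2Cl2, rt
Reagents that add atoms: none
Why: Oxoammonium-mediated oxidation is selective for the primary allylic alcohol over the two secondary alcohols and, as in the oxidation of nerol to neral, should preserve the Z geometry of the enal.

**Compound list**

1 | methyl 4,4-dimethoxybutanoate | COC(=O)CCC(OC)OC | starting material
2 | 4,4-dimethoxybutanal | O=CCCC(OC)OC | intermediate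
3 | methyl (E)-4-oxopent-2-enoate | COC(=O)/C=C/C(C)=O | starting material
4 | Michael adduct, methyl 3-formyl-5,5-dimethoxy-2-(2-oxopropyl)pentanoate (C5 as in the target) | COC(OC)C[C@H](C=O)[C@@H](CC(C)=O)C(=O)OC | intermediate
5 | methyl trans-2-(2,2-dimethoxyethyl)-5-oxocyclohex-3-ene-1-carboxylate | COC(OC)C[C@H]1[C@H](C(=O)OC)CC(=O)C=C1 | intermediate
6 | methyl 2-(2,2-dimethoxyethyl)-3-methyl-5-(trimethylsilyloxy)cyclohex-4-ene-1-carboxylate (C10 methyl α) | COC(OC)C[C@H]1[C@H](C(=O)OC)CC(O[Si](C)(C)C)=C[C@@H]1C | intermediate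
7 | methyl trans-2-(2,2-dimethoxyethyl)-3-methyl-5-oxocyclohex-3-ene-1-carboxylate | COC(OC)C[C@H]1[C@H](C(=O)OC)CC(=O)C=C1C | intermediate
8 | tertiary boronic ester ketone (10β-methyl, 10α-Bpin, 2-oxo) | COC(OC)C[C@H]1[C@H](C(=O)OC)CC(=O)C[C@]1(C)B2OC(C)(C)C(C)(C)O2 | intermediate
9 | 2α-alcohol of 8 | COC(OC)C[C@H]1[C@H](C(=O)OC)C[C@H](O)C[C@]1(C)B2OC(C)(C)C(C)(C)O2 | intermediate
10 | 2α-TBS ether of 9 | COC(OC)C[C@H]1[C@H](C(=O)OC)C[C@H](O[Si](C)(C)C(C)(C)C)C[C@]1(C)B2OC(C)(C)C(C)(C)O2 | intermediate
11 | 4α-methyl-4β-methoxycarbonyl boronic ester | COC(OC)C[C@H]1[C@@](C)(C(=O)OC)C[C@H](O[Si](C)(C)C(C)(C)C)C[C@]1(C)B2OC(C)(C)C(C)(C)O2 | intermediate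
12 | pent-4-yn-1-ol | OCCCC#C | starting material
13 | pent-4-yn-1-yl N,N-diisopropylcarbamate | CC(C)N(C(C)C)C(=O)OCCCC#C | intermediate
14 | methyl 6-(N,N-diisopropylcarbamoyloxy)hex-2-ynoate | CC(C)N(C(C)C)C(=O)OCCCC#CC(=O)OC | intermediate
15 | methyl (Z)-6-(N,N-diisopropylcarbamoyloxy)-3-methylhex-2-enoate | CC(C)N(C(C)C)C(=O)OCCC/C(C)=C\C(=O)OC | intermediate
16 | (Z)-6-hydroxy-4-methylhex-4-en-1-yl N,N-diisopropylcarbamate | CC(C)N(C(C)C)C(=O)OCCC/C(C)=C\CO | intermediate
17 | (Z)-6-(tert-butyldimethylsilyloxy)-4-methylhex-4-en-1-yl N,N-diisopropylcarbamate | CC(C)N(C(C)C)C(=O)OCCC/C(C)=C\CO[Si](C)(C)C(C)(C)C | intermediate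
18 | (S)-α-lithio carbamate of 17 (sparteine complex, ligand not drawn) | CC(C)N(C(C)C)C(=O)O[C@@H]([Li])CC/C(C)=C\CO[Si](C)(C)C(C)(C)C | intermediate
19 | lithium boronate complex of 11 and 18 | [Li+].COC(OC)C[C@H]1[C@@](C)(C(=O)OC)C[C@H](O[Si](C)(C)C(C)(C)C)C[C@]1(C)[B-]2(OC(C)(C)C(C)(C)O2)[C@H](OC(=O)N(C(C)C)C(C)C)CC/C(C)=C\CO[Si](C)(C)C(C)(C)C | intermediate
20 | secondary boronic ester (C9–Bpin, C9–C10 bond formed) | COC(OC)C[C@H]1[C@@](C)(C(=O)OC)C[C@H](O[Si](C)(C)C(C)(C)C)C[C@]1(C)[C@H](B2OC(C)(C)C(C)(C)O2)CC/C(C)=C\CO[Si](C)(C)C(C)(C)C | intermediate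
21 | lithium (1-ethoxyvinyl)boronate complex of 20 | [Li+].COC(OC)C[C@H]1[C@@](C)(C(=O)OC)C[C@H](O[Si](C)(C)C(C)(C)C)C[C@]1(C)[C@H]([B-]2(OC(C)(C)C(C)(C)O2)C(=C)OCC)CC/C(C)=C\CO[Si](C)(C)C(C)(C)C | intermediate
22 | 2-ethoxyalkene (enol ether at C8) | COC(OC)C[C@H]1[C@@](C)(C(=O)OC)C[C@H](O[Si](C)(C)C(C)(C)C)C[C@]1(C)[C@H](C(=C)OCC)CC/C(C)=C\CO[Si](C)(C)C(C)(C)C | intermediate
23 | methyl ketone (C8=O) | COC(OC)C[C@H]1[C@@](C)(C(=O)OC)C[C@H](O[Si](C)(C)C(C)(C)C)C[C@]1(C)[C@H](C(C)=O)CC/C(C)=C\CO[Si](C)(C)C(C)(C)C | intermediate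
24 | alkenyl triflate | COC(OC)C[C@H]1[C@@](C)(C(=O)OC)C[C@H](O[Si](C)(C)C(C)(C)C)C[C@]1(C)[C@H](C(=C)OS(=O)(=O)C(F)(F)F)CC/C(C)=C\CO[Si](C)(C)C(C)(C)C | intermediate
25 | C19 primary alcohol | COC(OC)C[C@H]1[C@@](C)(CO)C[C@H](O[Si](C)(C)C(C)(C)C)C[C@]1(C)[C@H](C(=C)OS(=O)(=O)C(F)(F)F)CC/C(C)=C\CO[Si](C)(C)C(C)(C)C | intermediate
26 | C19 acetate | COC(OC)C[C@H]1[C@@](C)(COC(C)=O)C[C@H](O[Si](C)(C)C(C)(C)C)C[C@]1(C)[C@H](C(=C)OS(=O)(=O)C(F)(F)F)CC/C(C)=C\CO[Si](C)(C)C(C)(C)C | intermediate
27 | aldehyde diol alkenyl triflate (cyclisation precursor) | O=CC[C@H]1[C@@](C)(COC(C)=O)C[C@H](O)C[C@]1(C)[C@H](C(=C)OS(=O)(=O)C(F)(F)F)CC/C(C)=C\CO | intermediate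
28 | 19-acetoxylabda-8(17),13Z-diene-2α,7α,15-triol | C=C1[C@H](O)C[C@H]2[C@@](C)(COC(C)=O)C[C@H](O)C[C@]2(C)[C@H]1CC/C(C)=C\CO | intermediate
29 | 2α,7α-dihydroxy-15-oxolabda-8(17),13Z-dien-19-yl acetate | C=C1[C@H](O)C[C@H]2[C@@](C)(COC(C)=O)C[C@H](O)C[C@]2(C)[C@H]1CC/C(C)=C\C=O | target

**Step count**

Total step count: 21 steps. Longest linear sequence: 16 steps (steps 1–8 and 14–21); steps 9–13 build the side-chain fragment.

**Steps most likely to fail**

Step 14. What may go wrong: slow and reversible formation of the boronate complex at the hindered tertiary boron atom, so that the lithiated carbamate decomposes or adds to the ester before the 1,2-migration takes place. Fallback (the roles of the partners are exchanged, so that the boronate complex forms at an unhindered primary boronic ester): setting out from 11, Matteson homologation with chloromethyllithium (ICH2Cl, n-BuLi, THF, −78 °C → rt) would give the primary boronic ester F1, oxidation (NaBO3·4H2O, THF/H2O) the neopentyl alcohol F2, and carbamoylation (iPr2NC(O)Cl, Et3N) the ring carbamate F3. The side-chain partner would be made from (Z)-3-iodobut-2-en-1-ol by silylation to the alkenyl iodide F4 and B-alkyl Suzuki–Miyaura coupling (Pd(dppf)Cl2, K3PO4) with the 9-BBN adduct F5 of vinylboronic acid pinacol ester, which gives the side-chain boronic ester F6. Lithiation of F3 (sBuLi, (+)-sparteine surrogate, Et2O, −78 °C; the hindered C19 ester is expected to survive), addition of F6 and MgBr2-promoted 1,2-migration would then deliver 20, where the route is rejoined.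

Step 20. What may go wrong: poor facial selectivity in the addition of the alkenylchromium centre to the aldehyde, so that the 7β epimer forms beside or instead of the 7α-alcohol. Fallback (C7 is set by a catalyst-controlled reduction and not in the C–C bond formation): setting out from 26, the dimethyl acetal alone would be cleaved (Et3SiOTf, 2,4,6-collidine, CH2Cl2, then water) to the bis-silylated aldehyde F7. The same Ni/Cr cyclisation would give the C7 epimeric alcohols F8 (7β epimer drawn), and Dess–Martin oxidation would converge them on the exocyclic enone F9. CBS reduction ((S)-2-methyl-CBS-oxazaborolidine, catecholborane, −78 °C), with hydride delivered to the β face, would give the 7α-alcohol F10, and aqueous HF in MeCN would remove both silyl groups and return the route at 28.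

Step 6. What may go wrong: poor facial selectivity of the ketone reduction, giving the axial 2β-alcohol beside the equatorial one. Fallback (inversion in place of direct reduction): setting out from 8, K(sBu)3BH in THF at −78 °C would attack from the equatorial side and give the axial 2β-alcohol F11 cleanly; Mitsunobu inversion (PPh3, DIAD, 4-nitrobenzoic acid) would give the 2α 4-nitrobenzoate F12, and methanolysis (K2CO3, MeOH) would return the route at 9.

Further compounds
F1 | step 14 | primary boronic ester from one-carbon homologation of 11 (C10–CH2–Bpin) | COC(OC)C[C@H]1[C@@](C)(C(=O)OC)C[C@H](O[Si](C)(C)C(C)(C)C)C[C@]1(C)CB2OC(C)(C)C(C)(C)O2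
F2 | step 14 | neopentyl alcohol (C10–CH2OH) | COC(OC)C[C@H]1[C@@](C)(C(=O)OC)C[C@H](O[Si](C)(C)C(C)(C)C)C[C@]1(C)CO
F3 | step 14 | ring carbamate (C10–CH2–OC(O)N(iPr)2) | COC(OC)C[C@H]1[C@@](C)(C(=O)OC)C[C@H](O[Si](C)(C)C(C)(C)C)C[C@]1(C)COC(=O)N(C(C)C)C(C)C
F4 | step 14 | (Z)-tert-butyl(3-iodobut-2-enyloxy)dimethylsilane | C/C(I)=C/CO[Si](C)(C)C(C)(C)C
F5 | step 14 | 9-[2-(4,4,5,5-tetramethyl-1,3,2-dioxaborolan-2-yl)ethyl]-9-borabicyclo[3.3.1]nonane | CC1(C)OB(CCB2C3CCCC2CCC3)OC1(C)C
F6 | step 14 | (Z)-tert-butyldimethyl[3-methyl-5-(4,4,5,5-tetramethyl-1,3,2-dioxaborolan-2-yl)pent-2-enyloxy]silane | CC1(C)OB(CC/C(C)=C\CO[Si](C)(C)C(C)(C)C)OC1(C)C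
F7 | step 20 | bis-silylated aldehyde alkenyl triflate | O=CC[C@H]1[C@@](C)(COC(C)=O)C[C@H](O[Si](C)(C)C(C)(C)C)C[C@]1(C)[C@H](C(=C)OS(=O)(=O)C(F)(F)F)CC/C(C)=C\CO[Si](C)(C)C(C)(C)C
F8 | step 20 | bis-silylated 7β-alcohol (C7 epimer) | C=C1[C@@H](O)C[C@H]2[C@@](C)(COC(C)=O)C[C@H](O[Si](C)(C)C(C)(C)C)C[C@]2(C)[C@H]1CC/C(C)=C\CO[Si](C)(C)C(C)(C)C
F9 | step 20 | bis-silylated 7-oxo-8(17)-ene (exocyclic enone) | C=C1C(=O)C[C@H]2[C@@](C)(COC(C)=O)C[C@H](O[Si](C)(C)C(C)(C)C)C[C@]2(C)[C@H]1CC/C(C)=C\CO[Si](C)(C)C(C)(C)C
F10 | step 20 | bis-silylated 7α-alcohol | C=C1[C@H](O)C[C@H]2[C@@](C)(COC(C)=O)C[C@H](O[Si](C)(C)C(C)(C)C)C[C@]2(C)[C@H]1CC/C(C)=C\CO[Si](C)(C)C(C)(C)C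
F11 | step 6 | axial 2β-alcohol (C2 epimer of 9) | COC(OC)C[C@H]1[C@H](C(=O)OC)C[C@@H](O)C[C@]1(C)B2OC(C)(C)C(C)(C)O2
F12 | step 6 | 2α 4-nitrobenzoate | COC(OC)C[C@H]1[C@H](C(=O)OC)C[C@H](OC(=O)c2ccc(cc2)[N+](=O)[O-])C[C@]1(C)B3OC(C)(C)C(C)(C)O3
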